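**Plan**
- **Cuts, from the outside in:** C8–CH2 (prenyl, Stille), C6–C(=O) (benzoyl, Friedel–Crafts), C8–Br and the two O–CH3 bonds. These lead back to (R)-5,7-dimethoxy-4-phenylchroman-2-one. Cutting C2–C3 and C3–C4 then removes the methylene C3.
- **Enabling feature:** in the lactone ring O1–C2(=O)–C3–C4–C4a–C8a, C3 is a bare CH2 between the carbonyl C2 and the stereocentre C4. Without it the ring is the five-membered lactone of a 3-phenylbenzofuran-2-one, whose O-silyl enol form is a furan with a ketene-acetal C2=C3 bond that can take CH2 back up.
- **Ring order, forward:** benzofuranone ring (3,5-dimethoxyphenol + mandelic acid), aromatic silyloxyfuran, cyclopropane fused to the dearomatised furan, then cleavage of the shared bond so the five-membered ring becomes the six-membered lactone. C8–Br, C6–benzoyl, free phenols and C8–prenyl follow.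
- **Stereochemistry:** a chiral dipeptide on the zinc carbenoid picks the furan face and sets both cyclopropane carbons. The benzylic one becomes C4 by protonation with inversion, (6bR) to (4R), and no later step touches C4.

Key step: step 3

Remark: precedent does not predict which face a given enantiomer of N-Boc-Val-Pro-OMe (CC(C)C(NC(=O)OC(C)(C)C)C(=O)N1CCCC1C(=O)OC) selects on this alkene class, so its stereocentres are left unspecified in the SMILES and the one (L,L or D,D) that gives the drawn configuration of 5 is used; the ligand comes from one routine coupling of Boc-valine with proline methyl ester, is recovered, and is not counted as a step.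

**Step 1**
Reactants: 1 3,5-dimethoxyphenol; 2 (±)-mandelic acid
Product: 3 (±)-4,6-dimethoxy-3-phenylbenzofuran-2(3H)-one
Conditions: TfOH (10 mol %), ClCH2CH2Cl, 4 Å MS, 80 °C, N2
Reagents that add atoms: none
Why: This is the classical phenol–mandelic acid condensation (acid-catalysed Friedel–Crafts hydroxyalkylation, then lactonisation), in which the benzylic cation attacks one of the two equivalent carbons ortho to the OH and the hydroxy acid closes to the five-membered lactone, whereas attack para to OH leaves a carboxylic acid that a bicarbonate wash removes; C3 may stay racemic because step 2 erases it.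

**Step 2**
Reactants: 3 (±)-4,6-dimethoxy-3-phenylbenzofuran-2(3H)-one
Product: 4 tert-butyl[(4,6-dimethoxy-3-phenylbenzofuran-2-yl)oxy]dimethylsilane
Conditions: TBSOTf, Et3N, CH2Cl2, 0 °C
Reagents that add atoms: tert-butyldimethylsilyl triflate, CC(C)(C)[Si](C)(C)OS(=O)(=O)C(F)(F)F
Why: Soft enolisation and O-silylation of the acidic, doubly activated C3–H lactone gives the silyl ketene acetal, a standard reaction of 3-arylbenzofuranones that is driven by aromatisation to the benzofuran.

**Step 3**
Reactants: 4 tert-butyl[(4,6-dimethoxy-3-phenylbenzofuran-2-yl)oxy]dimethylsilane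
Product: 5 (1aR,6bR)-1a-(tert-butyldimethylsilyloxy)-4,6-dimethoxy-6b-phenyl-1a,6b-dihydro-1H-cyclopropa[b]benzofuran (C1a = former furan C2, C6b = former furan C3, C1 = new CH2; cis-fused)
Conditions: Et2Zn (excess), CH2I2, N-Boc-Val-Pro-OMe (1.2 equiv, the enantiomer, L,L or D,D, that gives (1aR,6bR)-5), CH2Cl2, −40 → −20 °C; aq. NaHCO3/EDTA; short basic alumina column
Reagents that add atoms: diiodomethane, ICI
Why: Proposed new method: the iodomethylzinc unit bound to the deprotonated carbamate nitrogen of the dipeptide is electrophilic and hands its CH2 to the most electron-rich π bond, the C2=C3 ketene-acetal bond of the furan, through the concerted butterfly transition state of the Simmons–Smith reaction, so that C2–CH2 and C3–CH2 form in one event and only the weak furan aromaticity is lost. The closest known reaction types are the dipeptide–zinc enantioselective Simmons–Smith cyclopropanation of aryl silyl enol ethers and the racemic cyclopropanation of alkyl silyl ketene acetals; a heteroaromatic, tetrasubstituted ketene acetal has not been shown. The cyclopropane closes by suprafacial (2+1) addition to a ring alkene, which allows only the cis-fused 2-oxabicyclo[3.1.0]hexane. C1a and C6b are therefore tied to each other by the geometry of the addition, and their absolute sense is set by the face that the chiral ligand sphere on zinc leaves open. The step needs enantiofacial selectivity on a flat alkene, and the substrate helps by being rigid and strongly unsymmetrical in its plane: the bulky OTBS group at C2 and the phenyl ring at C3, held twisted by the peri 4-methoxy group, should leave one docking orientation in the ligand pocket, while the benzene rings are too electron-poor to compete for the carbenoid. Excess Et2Zn converts ZnI2 into the weaker Lewis acid EtZnI and the TBS group resists iodide attack at silicon, which should prevent early opening of 5 to a zinc homoenolate.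

**Step 4**
Reactants: 5 (1aR,6bR)-silyloxycyclopropa[b]benzofuran
Product: 7 (R)-5,7-dimethoxy-4-phenylchroman-2-one, via cyclopropanol hemiketal 6 (not isolated)
Conditions: TBAF (1 M in THF, 1.2 equiv), AcOH (1.0 equiv), MeOH, −40 → 0 °C
Reagents that add atoms: none
Why: Proposed new method: fluoride frees the alkoxide of hemiketal 6, whose oxygen pushes into C1a and breaks the strained ring-fusion bond C1a–C6b toward the benzylic carbon, in preference to the C1a–C1 bond (primary carbanion) or the C–OAr bond (cyclopropanone), while methanol protonates the rear lobe of C6b, which lies in the arene plane next to the peri methoxy oxygen and leads directly to the half-chair with a pseudo-axial phenyl group, so that (6bR) should become (4R) by inversion; the non-coordinating Bu4N+ cation and the dissociating protic solvent favour rear-side protonation, and the acetate buffer takes up the base equivalent so that no methoxide opens the new lactone; the closest known reaction types are the base-induced opening of 2-arylcyclopropanols toward the benzylic carbon with inversion and the opening of 1-alkoxy-1-silyloxycyclopropanes to esters, neither of which has been shown on a fused, diaryl-substituted case or as a lactone ring expansion.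

**Step 5**
Reactants: 7 (R)-5,7-dimethoxy-4-phenylchroman-2-one
Product: 8 (R)-8-bromo-5,7-dimethoxy-4-phenylchroman-2-one
Conditions: NBS (1.0 equiv), MeCN, −10 → 0 °C, dark
Reagents that add atoms: N-bromosuccinimide, O=C1CCC(=O)N1Br
Why: In this electrophilic aromatic bromination C8 (para to 5-OMe, ortho to 7-OMe and O1) is the electronically favoured and less shielded carbon, since the C4 phenyl group turns the 5-O-methyl toward C6, in line with the C8 preference known for 5,7-dialkoxychromans and 5,7-dimethoxycoumarins; darkness and low temperature suppress radical attack at the benzylic C4–H.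

**Step 6**
Reactants: 8 (R)-8-bromo-5,7-dimethoxy-4-phenylchroman-2-one; 9 benzoyl chloride
Product: 10 (R)-6-benzoyl-8-bromo-5,7-dimethoxy-4-phenylchroman-2-one
Conditions: AgOTf, 2,6-di-tert-butyl-4-methylpyridine, CH2Cl2, 0 °C → rt
Reagents that add atoms: none
Why: This is a Friedel–Crafts acylation with an acyl triflate made in situ from 9 and AgOTf, in which the slim benzoylium ion attacks C6, the only free carbon of the activated ring (ortho to both methoxy groups, para to O1) and far more nucleophilic than either phenyl ring, while the hindered pyridine traps TfOH so that acid-induced loss or migration of the C8 bromine and ionisation at C4 are avoided.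

**Step 7**
Reactants: 10 (R)-6-benzoyl-8-bromo-5,7-dimethoxy-4-phenylchroman-2-one
Product: 11 (R)-6-benzoyl-8-bromo-5,7-dihydroxy-4-phenylchroman-2-one
Conditions: BBr3 (4 equiv), CH2Cl2, −78 → 0 °C; ice/1 M HCl
Reagents that add atoms: none
Why: Boron tribromide cleaves both aryl methyl ethers, helped by the flanking ketone, while aryl bromide, diaryl ketone and aryl lactone should be inert at or below 0 °C, and the lactone cannot slip to O5 because the meta-disposed O1 and O5 cannot share C2 in one tetrahedral intermediate, so the regiochemistry holds as long as no external nucleophile opens the ring (hence the cold acidic quench).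

**Step 8**
Reactants: 11 (R)-6-benzoyl-8-bromo-5,7-dihydroxy-4-phenylchroman-2-one; 12 tributyl(3-methylbut-2-enyl)stannane
Product: 13 (R)-6-benzoyl-5,7-dihydroxy-8-(3-methylbut-2-enyl)-4-phenylchroman-2-one (CNP0313865.1)
Conditions: Pd(PPh3)4 (10 mol %), toluene, 100 °C, degassed
Reagents that add atoms: none
Why: In this Stille coupling, oxidative addition into C8–Br, prenyl transfer from tin and reductive elimination at the unsubstituted allyl terminus should give the linear prenyl group, and the medium, free of added acid or base, tolerates the chelated phenols, keeps the lactone closed and spares the ortho-prenylphenol from chroman formation.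

**Compound list**
1 | 3,5-dimethoxyphenol | COc1cc(O)cc(OC)c1 | starting material
2 | (±)-mandelic acid | OC(C(=O)O)c1ccccc1 | starting material
3 | (±)-4,6-dimethoxy-3-phenylbenzofuran-2(3H)-one | COc1cc(OC)c2c(c1)OC(=O)C2c1ccccc1 | intermediate
4 | tert-butyl[(4,6-dimethoxy-3-phenylbenzofuran-2-yl)oxy]dimethylsilane | COc1cc(OC)c2c(c1)oc(O[Si](C)(C)C(C)(C)C)c2-c1ccccc1 | intermediate
5 | (1aR,6bR)-1a-(tert-butyldimethylsilyloxy)-4,6-dimethoxy-6b-phenyl-1a,6b-dihydro-1H-cyclopropa[b]benzofuran | COc1cc(OC)c2c(c1)O[C@@]1(O[Si](C)(C)C(C)(C)C)C[C@@]21c1ccccc1 | intermediate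
6 | (1aS,6bR)-4,6-dimethoxy-6b-phenyl-1,6b-dihydro-1aH-cyclopropa[b]benzofuran-1a-ol (hemiketal, reacts as its alkoxide) | COc1cc(OC)c2c(c1)O[C@@]1(O)C[C@@]21c1ccccc1 | intermediate
7 | (R)-5,7-dimethoxy-4-phenylchroman-2-one | COc1cc(OC)c2c(c1)OC(=O)C[C@@H]2c1ccccc1 | intermediate
8 | (R)-8-bromo-5,7-dimethoxy-4-phenylchroman-2-one | COc1cc(OC)c2c(c1Br)OC(=O)C[C@@H]2c1ccccc1 | intermediate
9 | benzoyl chloride | O=C(Cl)c1ccccc1 | starting material
10 | (R)-6-benzoyl-8-bromo-5,7-dimethoxy-4-phenylchroman-2-one | COc1c(C(=O)c3ccccc3)c(OC)c2c(c1Br)OC(=O)C[C@@H]2c1ccccc1 | intermediate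
11 | (R)-6-benzoyl-8-bromo-5,7-dihydroxy-4-phenylchroman-2-one | Oc1c(C(=O)c3ccccc3)c(O)c2c(c1Br)OC(=O)C[C@@H]2c1ccccc1 | intermediate
12 | tributyl(3-methylbut-2-enyl)stannane | CC(C)=CC[Sn](CCCC)(CCCC)CCCC | starting material
13 | (R)-6-benzoyl-5,7-dihydroxy-8-(3-methylbut-2-enyl)-4-phenylchroman-2-one | CC(C)=CCc1c(O)c(C(=O)c2ccccc2)c(O)c2c1OC(=O)C[C@@H]2c1ccccc1 | target

Total step count: 8. Longest linear sequence: 8 (1 → 13).

**Steps most likely to fail**

**Step 3.**
- *What may go wrong:* facial discrimination on the flat tetrasubstituted bond may be poor. Methylene transfer to the crowded alkene may also be so slow that zinc Lewis acids open the product first.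
- *Fallback (known chemistry):* it sets out from 1 and returns at 7. Palladium-catalysed hydroarylation and lactonisation of 1 with ethyl propiolate (Pd(OAc)2, TFA, CH2Cl2, rt) should give 5,7-dimethoxycoumarin F1. A Hayashi–Miyaura 1,4-addition of phenylboronic acid (Rh(acac)(C2H4)2, (R)-Segphos, dioxane/H2O, 60 °C) should then set C4 and deliver 7.

**Step 4.**
- *What may go wrong:* the aryl-stabilised carbanion may live long enough to flatten, which erodes the enantiomeric purity. An acid-type opening with retention may run beside the alkoxide pathway, or the external C1a–C1 bond may break instead.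
- *Fallback (known chemistry):* it sets out from 1 and returns at 7. Pechmann condensation of 1 with ethyl benzoylacetate (TFA, reflux) should give 5,7-dimethoxy-4-phenylcoumarin F2. Copper hydride asymmetric conjugate reduction follows (Cu(OAc)2, DTBM-Segphos in the enantiomer that gives (R), diethoxymethylsilane, t-BuOH, toluene). On coumarins this reduction runs on to the lactol, so it should give (4R)-5,7-dimethoxy-4-phenylchroman-2-ol F3. Oxidation (TEMPO, PhI(OAc)2, CH2Cl2) returns 7.

**Step 6.**
- *What may go wrong:* acylation between two methoxy groups on a bromine-deactivated ring may be too slow, and loss or migration of the bromine could then steer the acyl group to C8.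
- *Fallback:* it sets out from 8 and returns at 10, using a smaller electrophile.
  - Rieche formylation (Cl2CHOMe, TiCl4, CH2Cl2, −78 → 0 °C), guided by titanium bound to the two methoxy oxygens, should give (R)-8-bromo-5,7-dimethoxy-2-oxo-4-phenylchroman-6-carbaldehyde F4.
  - Aldehyde-selective phenyl transfer with PhTi(OiPr)3 (THF, −40 °C), which leaves the lactone alone, should give (4R)-8-bromo-6-[hydroxy(phenyl)methyl]-5,7-dimethoxy-4-phenylchroman-2-one F5 as a carbinol epimer mixture.
  - Dess–Martin oxidation then gives 10.

**Further compounds**
F1 | step 3 | 5,7-dimethoxycoumarin | COc1cc(OC)c2ccc(=O)oc2c1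
F2 | step 4 | 5,7-dimethoxy-4-phenylcoumarin | COc1cc(OC)c2c(-c3ccccc3)cc(=O)oc2c1
F3 | step 4 | (4R)-5,7-dimethoxy-4-phenylchroman-2-ol | COc1cc(OC)c2c(c1)OC(O)C[C@@H]2c1ccccc1
F4 | step 6 | (R)-8-bromo-5,7-dimethoxy-2-oxo-4-phenylchroman-6-carbaldehyde | COc1c(C=O)c(OC)c2c(c1Br)OC(=O)C[C@@H]2c1ccccc1
F5 | step 6 | (4R)-8-bromo-6-[hydroxy(phenyl)methyl]-5,7-dimethoxy-4-phenylchroman-2-one | COc1c(C(O)c3ccccc3)c(OC)c2c(c1Br)OC(=O)C[C@@H]2c1ccccc1
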